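Ring A is made last. Its resorcinol pattern (O on C5 and C7, H on C6 and C8) arises when C5 is a ketene carbonyl carbon, C6 and C7 the two carbons of a terminal ynol ether, C8 a former diazo carbon, and C4a/C8a the enol-ether double bond of a ready-made 4-pyranone, the future heterocyclic ring. One photochemical operation therefore turns a pyranonyl diazomethyl ketone that already carries the complete protected (S)-3-silyloxyheptanoate chain, plus methoxyacetylene, into the 5-hydroxy-7-methoxychromone via Wolff rearrangement, cyclobutenone formation and two electrocyclic events. The diazoketone is assembled convergently from a pyranone acid and a chiral iodide; O-methylation and acidolysis complete the target.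

Key step: step 9

Remarks on the chemistry
(a) The silyl ether and tert-butyl ester are kept so that one acid treatment finishes the synthesis. For that reason the chain is joined only after the pyranone acid has been made in hot acid, the acid chloride is made without HCl, and the coupling uses a pyranone dienolate that is a weaker base than an ester enolate.
(b) Metal enolates, dianions and acetylides that are only deprotonated forms of numbered compounds are not numbered separately.
(c) Assumption: in step 2 the (S)-BINAP catalyst is taken to give the (S)-alcohol, by analogy with simple 3-oxoalkanoates; this should be confirmed on 5 by Mosher ester analysis. CH2CO2R outranks the alkyl chain at every stage, so the descriptor stays (S) from 5 to 25.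

Step 1
Reactants: 1 4-chlorobutanoyl chloride; 2 Meldrum's acid
Product: 4 tert-butyl 6-chloro-3-oxohexanoate, via acyl Meldrum's acid 3 (not isolated)
Conditions: pyridine (2 equiv), CH2Cl2, 0 °C to rt; dilute HCl wash; then t-BuOH, toluene, 90 °C
Reagents that add atoms: tert-butanol, CC(C)(C)O
Why: C-acylation of Meldrum's acid and thermal fragmentation to an acylketene that is trapped by tert-butanol (Meldrum's acid β-keto ester synthesis) is a non-basic entry to the β-keto ester, so the ω-chloride cannot alkylate an enolate.

Step 2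
Reactants: 4 tert-butyl 6-chloro-3-oxohexanoate
Product: 5 tert-butyl (S)-6-chloro-3-hydroxyhexanoate
Conditions: H2 (10 atm), RuCl2[(S)-BINAP] (0.2 mol %), MeOH, 50 °C
Reagents that add atoms: none
Why: Noyori asymmetric hydrogenation of a β-keto ester, in which the ester-chelated ketone is reduced on one face under control of the (S)-BINAP ligand, should set the only stereocentre of the target as (S).

Step 3
Reactants: 5 tert-butyl (S)-6-chloro-3-hydroxyhexanoate
Product: 6 tert-butyl (S)-3-(tert-butyldimethylsilyloxy)-6-chlorohexanoate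
Conditions: TBSCl, imidazole, DMF, rt
Reagents that add atoms: tert-butyldimethylsilyl chloride, CC(C)(C)[Si](C)(C)Cl
Why: Imidazole-promoted silylation of a secondary alcohol is mild enough that the chloro alcohol should not close to a tetrahydrofuran.

Step 4
Reactants: 6 tert-butyl (S)-3-(tert-butyldimethylsilyloxy)-6-chlorohexanoate
Product: 7 tert-butyl (S)-3-(tert-butyldimethylsilyloxy)-6-iodohexanoate
Conditions: NaI, NaHCO3 (cat.), acetone, reflux, dark
Reagents that add atoms: sodium iodide, [Na+].[I-]
Why: Finkelstein halide exchange, driven by precipitation of NaCl, should give the more reactive primary iodide without touching the silyl ether or the ester.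

Step 5
Reactants: 8 acetylacetone; 9 diethyl oxalate
Product: 12 6-methyl-4-oxo-4H-pyran-2-carboxylic acid, via ethyl 2,4,6-trioxoheptanoate 10 (not isolated), via ethyl 6-methyl-4-oxo-4H-pyran-2-carboxylate 11 (not isolated)
Conditions: LiN(iPr)2 (commercial solution, 2.1 equiv), THF, −78 to 0 °C; added to 9 (1.5 equiv), −78 °C to rt; then conc. HCl, 100 °C
Reagents that add atoms: water, O
Why: Claisen acylation of the acetylacetone 1,3-dianion at its terminal carbon, then acid-catalysed cyclodehydration of the 1,3,5-tricarbonyl compound to the 4-pyranone and ester hydrolysis in the same hot acid, is robust here because no protecting group is yet present.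

Step 6
Reactants: 12 6-methyl-4-oxo-4H-pyran-2-carboxylic acid; 7 tert-butyl (S)-3-(tert-butyldimethylsilyloxy)-6-iodohexanoate
Product: 13 (S)-6-[7-tert-butoxy-5-(tert-butyldimethylsilyloxy)-7-oxoheptyl]-4-oxo-4H-pyran-2-carboxylic acid
Conditions: 12 (1.3 equiv), LiN(iPr)2 (2.0 equiv per 12), THF/DMPU, −78 °C; then 7, −78 to −20 °C; cold 1 M HCl to pH 3
Reagents that add atoms: none
Why: Lateral (vinylogous) deprotonation of the methyl group of the lithium carboxylate gives a dienolate dianion that should be C-alkylated by the primary iodide (lateral metalation–alkylation of 2-methyl-4-pyranones and of methyl-substituted carboxylic acid dianions), and this dienolate is too weak a base to enolise the β-silyloxy ester.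

Step 7
Reactants: 13 (S)-6-[7-tert-butoxy-5-(tert-butyldimethylsilyloxy)-7-oxoheptyl]-4-oxo-4H-pyran-2-carboxylic acid
Product: 15 tert-butyl (S)-3-(tert-butyldimethylsilyloxy)-7-[6-(2-diazoacetyl)-4-oxo-4H-pyran-2-yl]heptanoate, via acid chloride 14 (not isolated)
Conditions: 1-chloro-N,N,2-trimethylprop-1-en-1-amine (1.05 equiv), CH2Cl2, 0 °C to rt; then CH2N2 (pre-formed ethereal solution, 2.5 equiv), Et2O, 0 °C
Reagents that add atoms: diazomethane, C=[N+]=[N-]
Why: The α-chloroenamine makes the acid chloride without releasing HCl, and this chloride, which has no α-hydrogen, acylates diazomethane (first stage of an Arndt–Eistert sequence) while the excess diazomethane scavenges HCl.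

Step 8
Reactants: 16 chloroacetaldehyde dimethyl acetal
Product: 18 methoxyacetylene, via 1-chloro-2-methoxyethene 17 (not isolated)
Conditions: NaNH2 (3 equiv), liq. NH3, −33 °C; NH3 evaporated; aq. NaCl, −70 °C to rt; distilled into cold toluene
Reagents that add atoms: none
Why: Two successive base-induced β-eliminations (methanol, then HCl) give the sodium acetylide, which is protonated on aqueous quench; this is the established preparation of this low-boiling ynol ether.

Step 9
Reactants: 15 tert-butyl (S)-3-(tert-butyldimethylsilyloxy)-7-[6-(2-diazoacetyl)-4-oxo-4H-pyran-2-yl]heptanoate; 18 methoxyacetylene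
Product: 23 tert-butyl (S)-3-(tert-butyldimethylsilyloxy)-7-(5-hydroxy-7-methoxy-4-oxo-4H-chromen-2-yl)heptanoate, via pyranonylketene 19 (not isolated), via methoxycyclobutenone 20 (not isolated), via dienylketene 21 (not isolated), via 4aH-dienone tautomer 22 (not isolated)
Conditions: 18 (5 equiv), degassed toluene, violet–blue LEDs (405–450 nm), 0–5 °C; then 90 °C
Reagents that add atoms: none
Why: Proposed new method: excitation of the long-wavelength diazoketone band, where the pyranone is transparent, expels N2 with 1,2-shift of the pyranone carbon to give ketene 19, whose carbonyl carbon is attacked by the nucleophilic CH terminus of the ynol ether to give cyclobutenone 20 by [2+2] cycloaddition; on warming, 20 opens reversibly (conrotatory, four electrons) to dienylketene 21, the isomer with ketene and pyranone cis closes onto the pyranone C–H carbon, and enolisation of dienone 22 gives the phenol. The closest known reaction type is the photo-Wolff (diazoketone) form of the Danheiser benzannulation with alkoxy- or silyloxyalkynes, in which an alkene or arene, not a 4-pyranone, supplies the last two ring carbons. Ring A is closed by a thermal disrotatory six-electron electrocyclisation that forms C4a–C5, after C8a–C8 has been made in the Wolff shift and C5–C6 and C7–C8 in the cycloaddition. No stereocentre is created, since the sp3 centres of 20 and 22 vanish on aromatisation, and the remote silyloxy centre is untouched. The regiochemistry needed (OMe on C7, meta to the C5 hydroxyl) is secured by the polarisation of methoxyacetylene, and the site of closure is unambiguous because the other neighbour of the ketene-bearing carbon is the ring oxygen. Closure should be easier than onto a benzene ring because the C4a=C8a enol-ether bond has little aromatic stabilisation to lose; the hydrogen-bonded C5 hydroxyl of 23 should resist acylation by ketene, and the ester and silyl ether are inert to light, ketene and 90 °C.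

Step 10
Reactants: 23 tert-butyl (S)-3-(tert-butyldimethylsilyloxy)-7-(5-hydroxy-7-methoxy-4-oxo-4H-chromen-2-yl)heptanoate
Product: 24 tert-butyl (S)-3-(tert-butyldimethylsilyloxy)-7-(5,7-dimethoxy-4-oxo-4H-chromen-2-yl)heptanoate
Conditions: MeI (excess), K2CO3, DMF, 40 °C
Reagents that add atoms: iodomethane, CI
Why: Williamson O-methylation of the hydrogen-bonded C5 phenol, the only acidic site, should proceed with excess reagent in a polar solvent, and carbonate is too weak to enolise the β-silyloxy ester.

Step 11
Reactants: 24 tert-butyl (S)-3-(tert-butyldimethylsilyloxy)-7-(5,7-dimethoxy-4-oxo-4H-chromen-2-yl)heptanoate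
Product: 25 (S)-7-(5,7-dimethoxy-4-oxo-4H-chromen-2-yl)-3-hydroxyheptanoic acid (penithochromone P)
Conditions: CF3CO2H/H2O (9:1), 0 °C to rt; then aq. NaHCO3/MeOH, rt; acidify to pH 3
Reagents that add atoms: none
Why: Acidolysis removes the tert-butyl ester (loss of isobutene) and hydrolyses the silyl ether in one operation, the bicarbonate stage cleaves any trifluoroacetate formed on the carbinol, and the aryl methyl ethers, the chromone and the non-ionisable stereocentre should be unaffected.

Compound list
1 | 4-chlorobutanoyl chloride | O=C(Cl)CCCCl | starting material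
2 | Meldrum's acid (2,2-dimethyl-1,3-dioxane-4,6-dione) | CC1(C)OC(=O)CC(=O)O1 | starting material
3 | 5-(4-chloro-1-hydroxybutylidene)-2,2-dimethyl-1,3-dioxane-4,6-dione (acyl Meldrum's acid) | CC1(C)OC(=O)C(=C(O)CCCCl)C(=O)O1 | intermediate (not isolated)
4 | tert-butyl 6-chloro-3-oxohexanoate | CC(C)(C)OC(=O)CC(=O)CCCCl | intermediate
5 | tert-butyl (S)-6-chloro-3-hydroxyhexanoate | ClCCC[C@H](O)CC(=O)OC(C)(C)C | intermediate
6 | tert-butyl (S)-3-(tert-butyldimethylsilyloxy)-6-chlorohexanoate | ClCCC[C@H](O[Si](C)(C)C(C)(C)C)CC(=O)OC(C)(C)C | intermediate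
7 | tert-butyl (S)-3-(tert-butyldimethylsilyloxy)-6-iodohexanoate | ICCC[C@H](O[Si](C)(C)C(C)(C)C)CC(=O)OC(C)(C)C | intermediate
8 | acetylacetone | CC(=O)CC(C)=O | starting material
9 | diethyl oxalate | CCOC(=O)C(=O)OCC | starting material
10 | ethyl 2,4,6-trioxoheptanoate | CCOC(=O)C(=O)CC(=O)CC(C)=O | intermediate (not isolated)
11 | ethyl 6-methyl-4-oxo-4H-pyran-2-carboxylate | CCOC(=O)c1cc(=O)cc(C)o1 | intermediate (not isolated)
12 | 6-methyl-4-oxo-4H-pyran-2-carboxylic acid | Cc1cc(=O)cc(C(=O)O)o1 | intermediate
13 | (S)-6-[7-tert-butoxy-5-(tert-butyldimethylsilyloxy)-7-oxoheptyl]-4-oxo-4H-pyran-2-carboxylic acid | O=C(O)c1cc(=O)cc(CCCC[C@H](O[Si](C)(C)C(C)(C)C)CC(=O)OC(C)(C)C)o1 | intermediate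
14 | tert-butyl (S)-3-(tert-butyldimethylsilyloxy)-7-[6-(chlorocarbonyl)-4-oxo-4H-pyran-2-yl]heptanoate | O=C(Cl)c1cc(=O)cc(CCCC[C@H](O[Si](C)(C)C(C)(C)C)CC(=O)OC(C)(C)C)o1 | intermediate (not isolated)
15 | tert-butyl (S)-3-(tert-butyldimethylsilyloxy)-7-[6-(2-diazoacetyl)-4-oxo-4H-pyran-2-yl]heptanoate | [N-]=[N+]=CC(=O)c1cc(=O)cc(CCCC[C@H](O[Si](C)(C)C(C)(C)C)CC(=O)OC(C)(C)C)o1 | intermediate (key-step precursor)
16 | chloroacetaldehyde dimethyl acetal | COC(CCl)OC | starting material
17 | 1-chloro-2-methoxyethene | COC=CCl | intermediate (not isolated)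
18 | methoxyacetylene | COC#C | intermediate (key-step precursor)
19 | tert-butyl (S)-3-(tert-butyldimethylsilyloxy)-7-[4-oxo-6-(2-oxoethenyl)-4H-pyran-2-yl]heptanoate (pyranonylketene) | O=C=Cc1cc(=O)cc(CCCC[C@H](O[Si](C)(C)C(C)(C)C)CC(=O)OC(C)(C)C)o1 | intermediate (not isolated)
20 | tert-butyl (3S)-3-(tert-butyldimethylsilyloxy)-7-[6-(2-methoxy-4-oxocyclobut-2-en-1-yl)-4-oxo-4H-pyran-2-yl]heptanoate (either configuration at the cyclobutenone CH) | COC1=CC(=O)C1c1cc(=O)cc(CCCC[C@H](O[Si](C)(C)C(C)(C)C)CC(=O)OC(C)(C)C)o1 | intermediate (not isolated)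
21 | tert-butyl (S)-3-(tert-butyldimethylsilyloxy)-7-[6-(2-methoxy-4-oxobuta-1,3-dien-1-yl)-4-oxo-4H-pyran-2-yl]heptanoate (ketene cis to the pyranone) | O=C=C/C(OC)=C\c1cc(=O)cc(CCCC[C@H](O[Si](C)(C)C(C)(C)C)CC(=O)OC(C)(C)C)o1 | intermediate (not isolated)
22 | tert-butyl (3S)-3-(tert-butyldimethylsilyloxy)-7-(7-methoxy-4,5-dioxo-4a,5-dihydro-4H-chromen-2-yl)heptanoate (either configuration at C4a) | COC1=CC(=O)C2C(=O)C=C(CCCC[C@H](O[Si](C)(C)C(C)(C)C)CC(=O)OC(C)(C)C)OC2=C1 | intermediate (not isolated)
23 | tert-butyl (S)-3-(tert-butyldimethylsilyloxy)-7-(5-hydroxy-7-methoxy-4-oxo-4H-chromen-2-yl)heptanoate | COc1cc(O)c2c(=O)cc(CCCC[C@H](O[Si](C)(C)C(C)(C)C)CC(=O)OC(C)(C)C)oc2c1 | intermediate (key-step product)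
24 | tert-butyl (S)-3-(tert-butyldimethylsilyloxy)-7-(5,7-dimethoxy-4-oxo-4H-chromen-2-yl)heptanoate | COc1cc(OC)c2c(=O)cc(CCCC[C@H](O[Si](C)(C)C(C)(C)C)CC(=O)OC(C)(C)C)oc2c1 | intermediate
25 | (S)-7-(5,7-dimethoxy-4-oxo-4H-chromen-2-yl)-3-hydroxyheptanoic acid (penithochromone P) | COc1cc(OC)c2c(=O)cc(CCCC[C@H](O)CC(=O)O)oc2c1 | target

Total step count: 11.
Longest linear sequence: 9 steps (1, 2, 3, 4, 6, 7, 9, 10, 11); steps 5 and 8 are side branches.

Steps most likely to fail

Step 9 (key step, proposed new method). The ketene may be lost to dimerisation or to oligomerisation of the ynol ether before cycloaddition. The sequence may also stall at the cyclobutenone, or the dienylketene may be trapped otherwise instead of closing onto the pyranone carbon, and stray short-wavelength light would start pyranone photochemistry. The fallback uses known chemistry, sets out from iodide 7 and returns at 24, with ring A bought instead of made. Commercial 2′-hydroxy-4′,6′-dimethoxyacetophenone is C-acetylated with ethyl acetate and NaH (Claisen condensation) to 1-(2-hydroxy-4,6-dimethoxyphenyl)butane-1,3-dione F1. Cyclodehydration of this diketone in HCl/acetic acid gives 5,7-dimethoxy-2-methyl-4H-chromen-4-one F2. Lateral lithiation of the 2-methyl group (LiN(iPr)2, THF, −78 °C) and alkylation with 7 then gives 24, which continues with step 11.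

Step 6. The dilithio species may aggregate or dissolve poorly, alkylation may be slow or occur on oxygen, and the dianion may act as a base and eliminate HI from 7. The fallback removes the carboxylate from the nucleophile; it sets out from 7 and returns at 13. Commercial 2,6-dimethyl-4H-pyran-4-one, used in excess, is deprotonated at one methyl group (LiN(iPr)2, THF, −78 °C) and alkylated with 7 to give tert-butyl (S)-3-(tert-butyldimethylsilyloxy)-7-(6-methyl-4-oxo-4H-pyran-2-yl)heptanoate F3. The remaining, more reactive methyl group is condensed with N,N-dimethylformamide dimethyl acetal (N-methylimidazole, 110 °C) to give tert-butyl (S)-3-(tert-butyldimethylsilyloxy)-7-{6-[(E)-2-(dimethylamino)ethenyl]-4-oxo-4H-pyran-2-yl}heptanoate F4. Periodate cleavage of the enamine (NaIO4, THF/H2O) gives tert-butyl (S)-3-(tert-butyldimethylsilyloxy)-7-(6-formyl-4-oxo-4H-pyran-2-yl)heptanoate F5, and Pinnick oxidation (NaClO2, NaH2PO4, 2-methylbut-2-ene) gives 13.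

Step 7. Diazomethane may add as a 1,3-dipole to the electron-poor pyranone double bond, and any unscavenged HCl would strip the acid-labile groups or convert the diazoketone into a chloromethyl ketone. The fallback introduces the diazo group by diazo transfer instead of acylating a diazoalkane; it sets out from 13 and returns at 15. Acid chloride 14, made as in step 7, is coupled with MeZnCl under Pd(PPh3)4 catalysis (Negishi acylation) to give tert-butyl (S)-7-(6-acetyl-4-oxo-4H-pyran-2-yl)-3-(tert-butyldimethylsilyloxy)heptanoate F6. Its enolate (LiN(SiMe3)2, THF, −78 °C) is trifluoroacetylated with 2,2,2-trifluoroethyl trifluoroacetate to give tert-butyl (S)-3-(tert-butyldimethylsilyloxy)-7-[4-oxo-6-(4,4,4-trifluoro-3-oxobutanoyl)-4H-pyran-2-yl]heptanoate F7. Detrifluoroacetylative diazo transfer with methanesulfonyl azide, Et3N and water in MeCN then gives 15.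

Further compounds
F1 | step 9 | 1-(2-hydroxy-4,6-dimethoxyphenyl)butane-1,3-dione | COc1cc(O)c(C(=O)CC(C)=O)c(OC)c1
F2 | step 9 | 5,7-dimethoxy-2-methyl-4H-chromen-4-one | COc1cc(OC)c2c(=O)cc(C)oc2c1
F3 | step 6 | tert-butyl (S)-3-(tert-butyldimethylsilyloxy)-7-(6-methyl-4-oxo-4H-pyran-2-yl)heptanoate | Cc1cc(=O)cc(CCCC[C@H](O[Si](C)(C)C(C)(C)C)CC(=O)OC(C)(C)C)o1
F4 | step 6 | tert-butyl (S)-3-(tert-butyldimethylsilyloxy)-7-{6-[(E)-2-(dimethylamino)ethenyl]-4-oxo-4H-pyran-2-yl}heptanoate | CN(C)/C=C/c1cc(=O)cc(CCCC[C@H](O[Si](C)(C)C(C)(C)C)CC(=O)OC(C)(C)C)o1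
F5 | step 6 | tert-butyl (S)-3-(tert-butyldimethylsilyloxy)-7-(6-formyl-4-oxo-4H-pyran-2-yl)heptanoate | O=Cc1cc(=O)cc(CCCC[C@H](O[Si](C)(C)C(C)(C)C)CC(=O)OC(C)(C)C)o1
F6 | step 7 | tert-butyl (S)-7-(6-acetyl-4-oxo-4H-pyran-2-yl)-3-(tert-butyldimethylsilyloxy)heptanoate | CC(=O)c1cc(=O)cc(CCCC[C@H](O[Si](C)(C)C(C)(C)C)CC(=O)OC(C)(C)C)o1
F7 | step 7 | tert-butyl (S)-3-(tert-butyldimethylsilyloxy)-7-[4-oxo-6-(4,4,4-trifluoro-3-oxobutanoyl)-4H-pyran-2-yl]heptanoate | O=C(CC(=O)C(F)(F)F)c1cc(=O)cc(CCCC[C@H](O[Si](C)(C)C(C)(C)C)CC(=O)OC(C)(C)C)o1
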